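The cyclohexenone (C1 ketone, C2 bearing CH2OH, C3 vinylic CH, C4 angelate, C5 isopropyl, C6 epoxy ester) is cut into a furan and an enal. C3, C2, C1 and C6 come from a 3-siloxy-4-(silyloxymethyl)furan whose ring oxygen becomes the C6 ester oxygen; C4 and C5 come from a (Z)-2-angeloyloxy enal. One catalytic asymmetric Diels–Alder reaction forms C3–C4 and C5–C6 and sets C4, C5 and C6 with the angelate in place. It exploits the 1,4-relationship across the six-membered ring between the C6–O bond and vinylic C3 beside the C1 carbonyl: after loss of the formyl activating group as CO, the 7-oxanorbornanone opens by β-elimination to the 6-hydroxy enone.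

Key step: step 8

Remark: angelic anhydride 10 and methyl angelate 18 are taken as commercially available.
Remark: the oxazaborolidinium salt for step 8 is used as the enantiomer that delivers the drawn configuration; the sense of face selection must be confirmed on 15. Both hands of the catalyst are equally accessible.
Remark: "C1–C6" in the Why lines is the target ring numbering given above; the bicyclic names carry their own locants.

Step 1
Reactants: 1 methyl 4-oxotetrahydrofuran-3-carboxylate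
Product: 2 methyl 4-[tert-butyl(dimethyl)silyl]oxy-2,5-dihydrofuran-3-carboxylate
Conditions: tBuMe2SiOTf, Et3N, CH2Cl2, 0 °C
Reagents that add atoms: tert-butyldimethylsilyl trifluoromethanesulfonate, CC(C)(C)[Si](C)(C)OS(=O)(=O)C(F)(F)F
Why: O-silylation of the β-keto ester (silyl enol ether formation) should give the conjugated enol ether between the two carbonyl-bearing carbons.

Step 2
Reactants: 2 methyl 4-[tert-butyl(dimethyl)silyl]oxy-2,5-dihydrofuran-3-carboxylate
Product: 3 methyl 4-[tert-butyl(dimethyl)silyl]oxyfuran-3-carboxylate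
Conditions: DDQ, 1,4-dioxane, rt
Reagents that add atoms: none
Why: DDQ dehydrogenation: hydride abstraction from the allylic CH2 next to the ring oxygen and proton loss should aromatise the 2,5-dihydrofuran to the furan with the silyl ether intact.

Step 3
Reactants: 3 methyl 4-[tert-butyl(dimethyl)silyl]oxyfuran-3-carboxylate
Product: 4 {4-[tert-butyl(dimethyl)silyl]oxyfuran-3-yl}methanol
Conditions: iBu2AlH, CH2Cl2, −78 °C; aq. KNaC4H4O6 (potassium sodium tartrate) work-up
Reagents that add atoms: none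
Why: Hydride reduction of the ester through the aldehyde to the primary alcohol, at a temperature where the silyl group should not migrate.

Step 4
Reactants: 4 {4-[tert-butyl(dimethyl)silyl]oxyfuran-3-yl}methanol
Product: 5 tert-butyl-({4-[tert-butyl(dimethyl)silyl]oxyfuran-3-yl}methoxy)diphenylsilane
Conditions: tBuPh2SiCl, imidazole, CH2Cl2, 0 °C
Reagents that add atoms: tert-butyl(chloro)diphenylsilane, CC(C)(C)[Si](Cl)(c1ccccc1)c1ccccc1
Why: Imidazole-promoted silylation of the primary alcohol without strong base avoids silyl migration and gives an ether that should survive the later acid hydrolysis of the enol silyl ether.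

Step 5
Reactants: 6 ethyl diethoxyacetate; 7 isobutylmagnesium bromide
Product: 9 1,1-diethoxy-4-methylpentan-2-one, via bromomagnesium hemiketalate 8 (not isolated)
Conditions: THF, −78 °C; then aq. NH4Cl
Reagents that add atoms: none
Why: Grignard addition to the α,α-dialkoxy ester should stop at the chelated tetrahedral magnesium hemiketalate, which collapses to the ketone only on quench.

Step 6
Reactants: 9 1,1-diethoxy-4-methylpentan-2-one; 10 angelic anhydride
Product: 12 (2Z)-1,1-diethoxy-4-methylpent-2-en-2-yl (2Z)-2-methylbut-2-enoate, via potassium enolate 11 (not isolated)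
Conditions: KN(SiMe3)2, THF, −78 °C; then 10, −78 to −40 °C
Reagents that add atoms: none
Why: Kinetic deprotonation at the CH2 group should give the (Z)-enolate (isopropyl-bearing carbon syn to oxygen, away from the bulky acetal), and O-acylation of the potassium enolate by the anhydride (enol ester formation) fixes isopropyl cis to the angeloyloxy group.

Step 7
Reactants: 12 (2Z)-1,1-diethoxy-4-methylpent-2-en-2-yl (2Z)-2-methylbut-2-enoate
Product: 13 (2Z)-4-methyl-1-oxopent-2-en-2-yl (2Z)-2-methylbut-2-enoate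
Conditions: 10% aq. oxalic acid on SiO2, CH2Cl2, rt
Reagents that add atoms: water, O
Why: Mild acetal hydrolysis through a conjugated oxocarbenium ion should release the enal while the enol ester stays intact.

Step 8
Reactants: 5 tert-butyl-({4-[tert-butyl(dimethyl)silyl]oxyfuran-3-yl}methoxy)diphenylsilane; 13 (2Z)-4-methyl-1-oxopent-2-en-2-yl (2Z)-2-methylbut-2-enoate
Product: 15 (1S,3S,4S,5S,6S)-5-formyl-2-oxo-6-(propan-2-yl)-3-{[tert-butyl(diphenyl)silyl]oxymethyl}-7-oxabicyclo[2.2.1]heptan-5-yl (2Z)-2-methylbut-2-enoate, via silyl enol ether cycloadduct 14 (not isolated)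
Conditions: 3,3-diphenyl-1-(2-methylphenyl)tetrahydro-1H,3H-pyrrolo[1,2-c][1,3,2]oxazaborole·HNTf2 (20 mol%, the antipode that furnishes 15), CH2Cl2, −78 to −40 °C; then 1 M HCl, THF, 0 °C
Reagents that add atoms: none
Why: The protonated chiral oxazaborolidine binds the formyl oxygen of 13, and furan 5 adds as the diene in a probably asynchronous [4+2] cycloaddition: furan C2 (between the ring oxygen and C–OSi) attacks the isopropyl-bearing β-carbon and furan C5 closes onto the α-carbon, so C5–C6 and C3–C4 form in one operation. The closest known reaction type is the chiral-Lewis-acid-catalysed Diels–Alder reaction of α-substituted acroleins with furans and with 2-siloxydienes. The carbocycle closes by suprafacial [4+2] cycloaddition to the 7-oxabicyclo[2.2.1]heptene, whose enol silyl ether is hydrolysed in the work-up by exo protonation (this centre is erased in step 10). The (Z)-alkene holds isopropyl and angeloyloxy cis, the exo-formyl transition state usual for α-substituted acroleins places both endo, that is trans to the oxygen bridge that becomes the C6 oxygen, and the catalyst sets the absolute configuration by shielding one face of the bound enal. The step needs addition to C=C and not to the formyl group, and head-to-tail regiochemistry; the match of the siloxy-activated furan C2 with the enal β-carbon should secure both.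

Step 9
Reactants: 15 (1S,3S,4S,5S,6S)-5-formyl-2-oxo-6-(propan-2-yl)-3-{[tert-butyl(diphenyl)silyl]oxymethyl}-7-oxabicyclo[2.2.1]heptan-5-yl (2Z)-2-methylbut-2-enoate
Product: 16 (1S,3S,4S,5S,6R)-2-oxo-6-(propan-2-yl)-3-{[tert-butyl(diphenyl)silyl]oxymethyl}-7-oxabicyclo[2.2.1]heptan-5-yl (2Z)-2-methylbut-2-enoate
Conditions: RhCl(PPh3)3 (1.1 equiv), degassed toluene, 100 °C
Reagents that add atoms: none
Why: Tsuji–Wilkinson decarbonylation (oxidative addition of the formyl C–H bond to monovalent rhodium, CO extrusion, reductive elimination) proceeds with retention, so the new C–H bond should be exo and the angelate stays endo; the saturated bicycle cannot undergo a retro-Diels–Alder reaction.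

Step 10
Reactants: 16 (1S,3S,4S,5S,6R)-2-oxo-6-(propan-2-yl)-3-{[tert-butyl(diphenyl)silyl]oxymethyl}-7-oxabicyclo[2.2.1]heptan-5-yl (2Z)-2-methylbut-2-enoate
Product: 17 (4R,5S,6S)-6-hydroxy-4-[(2Z)-2-methylbut-2-enoyloxy]-5-(propan-2-yl)-2-{[tert-butyl(diphenyl)silyl]oxymethyl}cyclohex-2-en-1-one
Conditions: 1,8-diazabicyclo[5.4.0]undec-7-ene (0.2 equiv), CH2Cl2, 0 °C
Reagents that add atoms: none
Why: E1cB β-elimination: enolisation of the ketone towards C2 expels the strained oxygen bridge from C3, which should unveil the C2=C3 enone and the C6 hydroxyl while C4, C5 and C6 are untouched.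

Step 11
Reactants: 18 methyl angelate
Product: 19 (2Z)-2-methylbut-2-en-1-ol
Conditions: iBu2AlH, Et2O, −78 to 0 °C
Reagents that add atoms: none
Why: Hydride reduction of the conjugated ester should give the allylic alcohol without isomerising the (Z)-alkene.

Step 12
Reactants: 19 (2Z)-2-methylbut-2-en-1-ol
Product: 20 [(2S,3R)-2,3-dimethyloxiran-2-yl]methanol
Conditions: Ti(OiPr)4 (10 mol%), diethyl L-(+)-tartrate (12 mol%), tBuOOH, 4 Å molecular sieves, CH2Cl2, −20 °C
Reagents that add atoms: tert-butyl hydroperoxide, CC(C)(C)OO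
Why: Sharpless asymmetric epoxidation: the titanium L-(+)-tartrate complex delivers oxygen to the face that gives the 2S epoxy alcohol, and syn addition transfers the (Z)-geometry to the 3R centre.

Step 13
Reactants: 20 [(2S,3R)-2,3-dimethyloxiran-2-yl]methanol
Product: 21 (2R,3R)-2,3-dimethyloxirane-2-carboxylic acid
Conditions: 2,2,6,6-tetramethylpiperidin-1-oxyl (TEMPO, 20 mol%), PhI(OAc)2 (2.2 equiv), MeCN/H2O 1:1, rt
Reagents that add atoms: water, O
Why: Oxoammonium-mediated oxidation takes the primary alcohol through the aldehyde hydrate to the acid under near-neutral conditions that should leave the epoxide closed; the descriptor at C2 changes only by priority.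

Step 14
Reactants: 17 (4R,5S,6S)-6-hydroxy-4-[(2Z)-2-methylbut-2-enoyloxy]-5-(propan-2-yl)-2-{[tert-butyl(diphenyl)silyl]oxymethyl}cyclohex-2-en-1-one; 21 (2R,3R)-2,3-dimethyloxirane-2-carboxylic acid
Product: 22 (4R,5R,6S)-4-[(2Z)-2-methylbut-2-enoyloxy]-6-{[(2R,3R)-2,3-dimethyloxiran-2-yl]carbonyloxy}-5-(propan-2-yl)-2-{[tert-butyl(diphenyl)silyl]oxymethyl}cyclohex-2-en-1-one
Conditions: N,N'-dicyclohexylcarbodiimide, 4-(dimethylamino)pyridine (10 mol%), CH2Cl2, 0 °C to rt
Reagents that add atoms: none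
Why: Steglich esterification of the α-hydroxy ketone with the epoxy acid touches no stereocentre, and the trans arrangement at C6 is the thermodynamically preferred one.

Step 15
Reactants: 22 (4R,5R,6S)-4-[(2Z)-2-methylbut-2-enoyloxy]-6-{[(2R,3R)-2,3-dimethyloxiran-2-yl]carbonyloxy}-5-(propan-2-yl)-2-{[tert-butyl(diphenyl)silyl]oxymethyl}cyclohex-2-en-1-one
Product: 23 (4R,5R,6S)-2-(hydroxymethyl)-4-[(2Z)-2-methylbut-2-enoyloxy]-6-{[(2R,3R)-2,3-dimethyloxiran-2-yl]carbonyloxy}-5-(propan-2-yl)cyclohex-2-en-1-one (CNP0293054.1)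
Conditions: HF·pyridine, pyridine, THF, 0 °C to rt
Reagents that add atoms: none
Why: Buffered fluoride-mediated desilylation should cleave the primary silyl ether while both esters, the enone and the epoxide remain.

Compound list
1 | methyl 4-oxotetrahydrofuran-3-carboxylate | COC(=O)C1COCC1=O | starting material
2 | methyl 4-[tert-butyl(dimethyl)silyl]oxy-2,5-dihydrofuran-3-carboxylate | COC(=O)C1=C(O[Si](C)(C)C(C)(C)C)COC1 | intermediate
3 | methyl 4-[tert-butyl(dimethyl)silyl]oxyfuran-3-carboxylate | COC(=O)c1cocc1O[Si](C)(C)C(C)(C)C | intermediate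
4 | {4-[tert-butyl(dimethyl)silyl]oxyfuran-3-yl}methanol | OCc1cocc1O[Si](C)(C)C(C)(C)C | intermediate
5 | tert-butyl-({4-[tert-butyl(dimethyl)silyl]oxyfuran-3-yl}methoxy)diphenylsilane (diene) | CC(C)(C)[Si](C)(C)Oc1cocc1CO[Si](c1ccccc1)(c1ccccc1)C(C)(C)C | intermediate
6 | ethyl diethoxyacetate | CCOC(=O)C(OCC)OCC | starting material
7 | isobutylmagnesium bromide | CC(C)C[Mg]Br | starting material
8 | bromomagnesium 1,1,2-triethoxy-4-methylpentan-2-olate (hemiketalate) | CCOC(OCC)C(O[Mg]Br)(OCC)CC(C)C | intermediate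
9 | 1,1-diethoxy-4-methylpentan-2-one | CCOC(OCC)C(=O)CC(C)C | intermediate
10 | angelic anhydride, (2Z)-2-methylbut-2-enoic anhydride | C/C=C(/C)C(=O)OC(=O)/C(C)=C\C | starting material
11 | potassium (2Z)-1,1-diethoxy-4-methylpent-2-en-2-olate | CCOC(OCC)/C([O-])=C/C(C)C.[K+] | intermediate
12 | (2Z)-1,1-diethoxy-4-methylpent-2-en-2-yl (2Z)-2-methylbut-2-enoate | CCOC(OCC)/C(OC(=O)/C(C)=C\C)=C/C(C)C | intermediate
13 | (2Z)-4-methyl-1-oxopent-2-en-2-yl (2Z)-2-methylbut-2-enoate (dienophile; isopropyl cis to angeloyloxy) | O=C/C(OC(=O)/C(C)=C\C)=C/C(C)C | intermediate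
14 | (1S,4S,5S,6S)-5-formyl-6-(propan-2-yl)-2-[tert-butyl(dimethyl)silyl]oxy-3-{[tert-butyl(diphenyl)silyl]oxymethyl}-7-oxabicyclo[2.2.1]hept-2-en-5-yl (2Z)-2-methylbut-2-enoate (5-exo formyl, 5-endo angelate, 6-endo isopropyl) | O=C[C@]1(OC(=O)/C(C)=C\C)[C@@H](C(C)C)[C@@H]2O[C@H]1C(CO[Si](c1ccccc1)(c1ccccc1)C(C)(C)C)=C2O[Si](C)(C)C(C)(C)C | intermediate
15 | (1S,3S,4S,5S,6S)-5-formyl-2-oxo-6-(propan-2-yl)-3-{[tert-butyl(diphenyl)silyl]oxymethyl}-7-oxabicyclo[2.2.1]heptan-5-yl (2Z)-2-methylbut-2-enoate (5-exo formyl, 5-endo angelate, 6-endo isopropyl, 3-endo silyloxymethyl) | O=C[C@]1(OC(=O)/C(C)=C\C)[C@@H](C(C)C)[C@@H]2O[C@H]1[C@H](CO[Si](c1ccccc1)(c1ccccc1)C(C)(C)C)C2=O | intermediate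
16 | (1S,3S,4S,5S,6R)-2-oxo-6-(propan-2-yl)-3-{[tert-butyl(diphenyl)silyl]oxymethyl}-7-oxabicyclo[2.2.1]heptan-5-yl (2Z)-2-methylbut-2-enoate (5-endo angelate, 6-endo isopropyl) | C/C=C(/C)C(=O)O[C@H]1[C@@H](C(C)C)[C@@H]2O[C@H]1[C@H](CO[Si](c1ccccc1)(c1ccccc1)C(C)(C)C)C2=O | intermediate
17 | (4R,5S,6S)-6-hydroxy-4-[(2Z)-2-methylbut-2-enoyloxy]-5-(propan-2-yl)-2-{[tert-butyl(diphenyl)silyl]oxymethyl}cyclohex-2-en-1-one | C/C=C(/C)C(=O)O[C@@H]1C=C(CO[Si](c2ccccc2)(c2ccccc2)C(C)(C)C)C(=O)[C@@H](O)[C@@H]1C(C)C | intermediate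
18 | methyl angelate, methyl (2Z)-2-methylbut-2-enoate | C/C=C(/C)C(=O)OC | starting material
19 | (2Z)-2-methylbut-2-en-1-ol | C/C=C(/C)CO | intermediate
20 | [(2S,3R)-2,3-dimethyloxiran-2-yl]methanol | OC[C@]1(C)O[C@@H]1C | intermediate
21 | (2R,3R)-2,3-dimethyloxirane-2-carboxylic acid | OC(=O)[C@]1(C)O[C@@H]1C | intermediate
22 | (4R,5R,6S)-4-[(2Z)-2-methylbut-2-enoyloxy]-6-{[(2R,3R)-2,3-dimethyloxiran-2-yl]carbonyloxy}-5-(propan-2-yl)-2-{[tert-butyl(diphenyl)silyl]oxymethyl}cyclohex-2-en-1-one | C/C=C(/C)C(=O)O[C@@H]1C=C(CO[Si](c2ccccc2)(c2ccccc2)C(C)(C)C)C(=O)[C@@H](OC(=O)[C@]2(C)O[C@@H]2C)[C@@H]1C(C)C | intermediate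
23 | (4R,5R,6S)-2-(hydroxymethyl)-4-[(2Z)-2-methylbut-2-enoyloxy]-6-{[(2R,3R)-2,3-dimethyloxiran-2-yl]carbonyloxy}-5-(propan-2-yl)cyclohex-2-en-1-one | C/C=C(/C)C(=O)O[C@@H]1C=C(CO)C(=O)[C@@H](OC(=O)[C@]2(C)O[C@@H]2C)[C@@H]1C(C)C | target

Total step count: 15.
Longest linear sequence: 9 steps (steps 1, 2, 3, 4, 8, 9, 10, 14, 15).

Steps most likely to fail

Step 8. The cationic boron catalyst may divert the siloxyfuran into addition at the formyl group (Mukaiyama aldol) or give poor face selection with the hindered trisubstituted enal. The fallback sets out from 5 and 13 and comes back at 22. The cycloaddition is run thermally without catalyst (toluene, 25–40 °C, then 1 M HCl/THF), which should give the same exo-formyl adduct as a racemate: 14 with its mirror image ent-cycloadduct F1, hydrolysed to 15 with its mirror image ent-keto aldehyde F2. The racemate is carried through steps 9 and 10, giving 16 with ent-bicyclic ketone F3 and then 17 with ent-hydroxy enone F4. Esterification with enantiopure 21 as in step 14 should give two diastereomers, 22 and the diastereomeric ester F5 built on the mirror-image core. These are separated by chromatography and 22 continues to step 15.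

Step 9. Extrusion of CO at the fully substituted carbon may be slow, with β-hydride elimination from the alkylrhodium hydride or isomerisation of the angelate at 100 °C. The fallback sets out from 15 and comes back at 16. Pinnick oxidation (NaClO2, NaH2PO4, 2-methylbut-2-ene, tBuOH/H2O) should give carboxylic acid F6. Coupling with N-hydroxyphthalimide (N,N'-dicyclohexylcarbodiimide, CH2Cl2) gives redox-active ester F7. Photoreductive decarboxylation (Ru(bpy)3Cl2 1 mol%, diethyl 2,6-dimethyl-1,4-dihydropyridine-3,5-dicarboxylate, blue light, rt) generates the tertiary α-acyloxy radical, which should take hydrogen on the open exo face to give 16.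

Step 6. The strongly basic enolate may undergo C-acylation, and the angeloyl unit may isomerise from Z to E (tiglate) or the enolate geometry may erode. The fallback sets out from 9 and comes back at 12. Soft enolisation (Me3SiCl, Et3N, NaI, MeCN) should give the isolable (Z)-trimethylsilyl enol ether F8. This neutral compound is O-acylated with 10 under catalytic tetrabutylammonium fluoride (THF, −78 °C), so that free enolate is present only in catalytic amount (fluoride-triggered acyl transfer), giving 12.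

Further compounds
F1 | step 8 | (1R,4R,5R,6R)-5-formyl-6-(propan-2-yl)-2-[tert-butyl(dimethyl)silyl]oxy-3-{[tert-butyl(diphenyl)silyl]oxymethyl}-7-oxabicyclo[2.2.1]hept-2-en-5-yl (2Z)-2-methylbut-2-enoate (enantiomer of 14) | O=C[C@@]1(OC(=O)/C(C)=C\C)[C@H](C(C)C)[C@H]2O[C@@H]1C(CO[Si](c1ccccc1)(c1ccccc1)C(C)(C)C)=C2O[Si](C)(C)C(C)(C)C
F2 | step 8 | (1R,3R,4R,5R,6R)-5-formyl-2-oxo-6-(propan-2-yl)-3-{[tert-butyl(diphenyl)silyl]oxymethyl}-7-oxabicyclo[2.2.1]heptan-5-yl (2Z)-2-methylbut-2-enoate (enantiomer of 15) | O=C[C@@]1(OC(=O)/C(C)=C\C)[C@H](C(C)C)[C@H]2O[C@@H]1[C@@H](CO[Si](c1ccccc1)(c1ccccc1)C(C)(C)C)C2=O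
F3 | step 8 | (1R,3R,4R,5R,6S)-2-oxo-6-(propan-2-yl)-3-{[tert-butyl(diphenyl)silyl]oxymethyl}-7-oxabicyclo[2.2.1]heptan-5-yl (2Z)-2-methylbut-2-enoate (enantiomer of 16) | C/C=C(/C)C(=O)O[C@@H]1[C@H](C(C)C)[C@H]2O[C@@H]1[C@@H](CO[Si](c1ccccc1)(c1ccccc1)C(C)(C)C)C2=O
F4 | step 8 | (4S,5R,6R)-6-hydroxy-4-[(2Z)-2-methylbut-2-enoyloxy]-5-(propan-2-yl)-2-{[tert-butyl(diphenyl)silyl]oxymethyl}cyclohex-2-en-1-one (enantiomer of 17) | C/C=C(/C)C(=O)O[C@H]1C=C(CO[Si](c2ccccc2)(c2ccccc2)C(C)(C)C)C(=O)[C@H](O)[C@H]1C(C)C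
F5 | step 8 | (4S,5S,6R)-4-[(2Z)-2-methylbut-2-enoyloxy]-6-{[(2R,3R)-2,3-dimethyloxiran-2-yl]carbonyloxy}-5-(propan-2-yl)-2-{[tert-butyl(diphenyl)silyl]oxymethyl}cyclohex-2-en-1-one (diastereomer of 22) | C/C=C(/C)C(=O)O[C@H]1C=C(CO[Si](c2ccccc2)(c2ccccc2)C(C)(C)C)C(=O)[C@H](OC(=O)[C@]2(C)O[C@@H]2C)[C@H]1C(C)C
F6 | step 9 | 5-endo-[(2Z)-2-methylbut-2-enoyloxy]-2-oxo-6-endo-(propan-2-yl)-3-{[tert-butyl(diphenyl)silyl]oxymethyl}-7-oxabicyclo[2.2.1]heptane-5-exo-carboxylic acid (configuration as in 15) | OC(=O)[C@]1(OC(=O)/C(C)=C\C)[C@@H](C(C)C)[C@@H]2O[C@H]1[C@H](CO[Si](c1ccccc1)(c1ccccc1)C(C)(C)C)C2=O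
F7 | step 9 | 1,3-dioxoisoindolin-2-yl ester of acid F6 | O=C(ON1C(=O)c2ccccc2C1=O)[C@]1(OC(=O)/C(C)=C\C)[C@@H](C(C)C)[C@@H]2O[C@H]1[C@H](CO[Si](c1ccccc1)(c1ccccc1)C(C)(C)C)C2=O
F8 | step 6 | [(2Z)-1,1-diethoxy-4-methylpent-2-en-2-yl]oxy(trimethyl)silane | CCOC(OCC)/C(=C/C(C)C)O[Si](C)(C)C
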